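**Retrosynthetic overview**

1. Feature: in the oxane ring (O1, C2–C6) the brominated carbon C3 lies between the hemiketal carbon C2 (bonded to O1, CH3, OH) and C4H2. The ring is therefore a 5-methyl-2,3-dihydrofuran (O1, C2, C4, C5, C6) with a CBr unit inserted into its enol ether bond C2=C4.
2. Target 24 ⇐ 3-bromo-5,6-dihydro-2H-pyran-2-ol 21 (1,4-reduction of its ring-opened α-bromoenone, then C3/C2 equilibration) ⇐ dihydrofuran 18 + CBr2 (forms C2–C3 and C3–C4; five- to six-membered ring expansion).
3. 18 ⇐ γ-hydroxy ketone (cyclodehydration) ⇐ E-bromovinyl alcohol 15 (Takai olefination, C8=C9) ⇐ α-chloro-α-methyl-γ-butyrolactone 12.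
4. C7 (tertiary chloride, side chain) from trans-selective chlorination of the lactone enolate; C5 from Evans alkylation of a levulinate-ketal imide with tert-butyl bromoacetate.
5. Ring order: temporary butyrolactone (step 5) → dihydrofuran (step 10) → transient cyclopropane and oxane (step 11) → oxane reopened and reclosed (step 12).

Key step: step 11

Assumption: C2 (hemiketal) and C3 (α to the masked ketone) are taken to be under thermodynamic control, the (2R,3S) target being the chair with C3–Br, C2–CH3 and the C5 side chain equatorial and the anomeric C2–OH axial.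

**Route**

Step 1
Reactants: 1 ethyl levulinate
Product: 2 ethyl 3-(2-methyl-1,3-dioxolan-2-yl)propanoate
Conditions: HOCH2CH2OH, TsOH·H2O (cat.), PhMe, reflux, Dean–Stark
Reagents that add atoms: ethylene glycol, OCCO
Why: Acid-catalysed ketalisation with azeotropic removal of water protects the ketone (future C2) as a dioxolane that tolerates all basic and hydride steps up to step 10.

Step 2
Reactants: 2 ethyl 3-(2-methyl-1,3-dioxolan-2-yl)propanoate
Product: 3 3-(2-methyl-1,3-dioxolan-2-yl)propanoic acid
Conditions: LiOH·H2O, THF/H2O, rt; then 1 M HCl to pH 4, 0 °C, immediate extraction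
Reagents that add atoms: lithium hydroxide, [Li+].[OH-]
Why: Saponification (acyl substitution by hydroxide) frees the acid; the ketal is inert to base, and brief cold acidification to pH 4 avoids its hydrolysis.

Step 3
Reactants: 3 3-(2-methyl-1,3-dioxolan-2-yl)propanoic acid; 4 (R)-4-benzyl-1,3-oxazolidin-2-one
Product: 6 (4R)-4-benzyl-3-[3-(2-methyl-1,3-dioxolan-2-yl)propanoyl]-1,3-oxazolidin-2-one, via mixed pivalic anhydride 5 (not isolated)
Conditions: t-BuCOCl, Et3N, THF, −20 °C; then 4, LiCl, −20 °C → rt
Reagents that add atoms: none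
Why: Mixed-anhydride N-acylation of the oxazolidinone; the unhindered acyl group of the pivalic mixed anhydride is transferred to the lithium-chloride-activated nitrogen.

Step 4
Reactants: 6 (4R)-4-benzyl-3-[3-(2-methyl-1,3-dioxolan-2-yl)propanoyl]-1,3-oxazolidin-2-one; 7 tert-butyl bromoacetate
Product: 8 tert-butyl (3S)-4-[(4R)-4-benzyl-2-oxo-1,3-oxazolidin-3-yl]-3-[(2-methyl-1,3-dioxolan-2-yl)methyl]-4-oxobutanoate
Conditions: NaN(SiMe3)2, THF, −78 °C; then 7, −78 → −40 °C
Reagents that add atoms: none
Why: Evans asymmetric alkylation; the chelated Z-sodium enolate is alkylated on the face away from the benzyl group, which with the (R)-auxiliary sets the (S) centre that becomes C5 of the target.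

Step 5
Reactants: 8 tert-butyl (3S)-4-[(4R)-4-benzyl-2-oxo-1,3-oxazolidin-3-yl]-3-[(2-methyl-1,3-dioxolan-2-yl)methyl]-4-oxobutanoate
Product: 10 (4S)-4-[(2-methyl-1,3-dioxolan-2-yl)methyl]oxolan-2-one, via hydroxy tert-butyl ester 9 (not isolated)
Conditions: LiBH4, H2O (1 equiv), Et2O, 0 °C; then CSA (cat.), PhMe, 60 °C
Reagents that add atoms: none
Why: LiBH4 reductively cleaves the activated exocyclic imide carbonyl while the tert-butyl ester and ketal are untouched, and the γ-hydroxy ester then lactonises under anhydrous acid catalysis (5-exo-trig acyl substitution) with loss of tert-butanol; the stereocentre is not involved.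

Step 6
Reactants: 10 (4S)-4-[(2-methyl-1,3-dioxolan-2-yl)methyl]oxolan-2-one
Product: 11 (3S,4S)-3-methyl-4-[(2-methyl-1,3-dioxolan-2-yl)methyl]oxolan-2-one
Conditions: LiN(i-Pr)2, THF, −78 °C; MeI, −78 → −40 °C
Reagents that add atoms: iodomethane, CI
Why: Lactone enolate alkylation; methyl iodide should enter trans to the C4 substituent, and the configuration of this centre is of no consequence because it is planarised again in step 7.

Step 7
Reactants: 11 (3S,4S)-3-methyl-4-[(2-methyl-1,3-dioxolan-2-yl)methyl]oxolan-2-one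
Product: 12 (3S,4R)-3-chloro-3-methyl-4-[(2-methyl-1,3-dioxolan-2-yl)methyl]oxolan-2-one
Conditions: LiN(i-Pr)2, THF, −78 °C; NCS, −78 → −40 °C; AcOH quench
Reagents that add atoms: N-chlorosuccinimide, ClN1C(=O)CCC1=O
Why: Electrophilic chlorination of the tetrasubstituted lithium enolate should occur on the face opposite the adjacent C4 substituent (1,2-induction in the five-membered ring), placing Cl trans to it and setting the quaternary (S) centre that becomes C7.

Step 8
Reactants: 12 (3S,4R)-3-chloro-3-methyl-4-[(2-methyl-1,3-dioxolan-2-yl)methyl]oxolan-2-one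
Product: 13 (3S,4R)-3-chloro-3-methyl-4-[(2-methyl-1,3-dioxolan-2-yl)methyl]oxolan-2-ol (anomeric mixture)
Conditions: i-Bu2AlH, CH2Cl2, −78 °C; aq. KNaC4H4O6
Reagents that add atoms: none
Why: Half-reduction of a lactone by i-Bu2AlH; the tetrahedral aluminium hemiacetal is stable at −78 °C and gives the lactol on work-up, and the chlorinated carbon has no hydrogen, so it cannot epimerise.

Step 9
Reactants: 13 (3S,4R)-3-chloro-3-methyl-4-[(2-methyl-1,3-dioxolan-2-yl)methyl]oxolan-2-ol; 14 bromoform
Product: 15 (2R,3S,4E)-5-bromo-3-chloro-3-methyl-2-[(2-methyl-1,3-dioxolan-2-yl)methyl]pent-4-en-1-ol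
Conditions: CrBr2, CHBr3, THF, 0 °C → rt, dark
Reagents that add atoms: none
Why: Takai–Utimoto olefination; the gem-dichromium carbenoid formed from bromoform and divalent chromium adds to the aldehyde tautomer of the lactol and eliminates E-selectively to the bromoalkene C8=C9, CrBr2 being used so that halide exchange cannot give a vinyl chloride.

Step 10
Reactants: 15 (2R,3S,4E)-5-bromo-3-chloro-3-methyl-2-[(2-methyl-1,3-dioxolan-2-yl)methyl]pent-4-en-1-ol
Product: 18 (3R)-3-[(2S,3E)-4-bromo-2-chlorobut-3-en-2-yl]-5-methyl-2,3-dihydrofuran, via hydroxy ketone 16 (not isolated), via cyclic hemiketal 17 (not isolated)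
Conditions: PPTS, THF/H2O, 50 °C; then PPTS (cat.), PhH, reflux, Dean–Stark; Et3N-washed silica
Reagents that add atoms: none
Why: Acid hydrolysis of the dioxolane, 5-exo-trig hemiketalisation and acid-catalysed dehydration with azeotropic removal of water should give the thermodynamically preferred endocyclic enol ether; the tertiary allylic chloride ionises poorly under this weak acid because the vinylic bromine destabilises the allyl cation.

Step 11
Reactants: 18 (3R)-3-[(2S,3E)-4-bromo-2-chlorobut-3-en-2-yl]-5-methyl-2,3-dihydrofuran; 14 bromoform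
Product: 21 (2R,5R)-3-bromo-5-[(2S,3E)-4-bromo-2-chlorobut-3-en-2-yl]-2-methyl-5,6-dihydro-2H-pyran-2-ol, via dibromocyclopropane 19 (not isolated), via oxocarbenium bromide 20 (not isolated)
Conditions: CHBr3 (excess), KOC(CH3)3 (portionwise), pentane, −30 → −10 °C; then NaHCO3, acetone/H2O, 0 °C → rt
Reagents that add atoms: water, O
Why: Tribromomethanide from bromoform and KOC(CH3)3 loses bromide to give singlet dibromocarbene, which adds in a concerted [2+1] fashion to the electron-rich enol ether bond C2=C4 on the face away from the C5 side chain, forming C2–C3 and C3–C4; in the 2-oxabicyclo[3.1.0]hexane 19 the ring oxygen assists disrotatory electrocyclic cleavage of the shared C2–C4 bond as the endo bromide leaves, and the six-membered allylic oxocarbenium ion 20 is hydrated at C2 in the buffered aqueous stage. The closest known reaction type is the dihalocarbene ring expansion of 2,3-dihydrofurans to 2-alkoxy- or 2-hydroxy-3-halo-5,6-dihydro-2H-pyrans. The cyclopropane closes by cheletropic [2+1] addition, and the oxane ring arises not by a cyclisation but by strain-driven one-carbon enlargement of the furan ring through opening of the zero-atom bridge. The only new stereocentre, the hemiketal C2, is under thermodynamic (anomeric) control, is drawn as its expected major anomer and re-equilibrates in step 12; the two cyclopropane centres are destroyed on opening. The step needs chemoselectivity for the enol ether over the bromoalkene, which the far higher nucleophilicity of the trisubstituted enol ether toward an electrophilic carbene secures; it also needs the tertiary allylic chloride and C5–H to survive, which is secured by adding base in portions to excess bromoform at low temperature (no standing alkoxide), by the absence of silver, and by hydration of 20 under bicarbonate buffer, which should outrun proton loss from C5.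

Step 12
Reactants: 21 (2R,5R)-3-bromo-5-[(2S,3E)-4-bromo-2-chlorobut-3-en-2-yl]-2-methyl-5,6-dihydro-2H-pyran-2-ol
Product: 24 (2R,3S,5R)-3-bromo-5-[(2S,3E)-4-bromo-2-chlorobut-3-en-2-yl]-2-methyloxan-2-ol, via open-chain bromoenone 22 (not isolated), via open-chain bromoketone 23 (not isolated)
Conditions: Hantzsch ester (diethyl 2,6-dimethyl-1,4-dihydropyridine-3,5-dicarboxylate), L-valine tert-butyl ester·CF3CO2H (20 mol%), 1,4-dioxane, 40 °C, dark, held until the C3 epimer ratio is constant
Reagents that add atoms: none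
Why: Ring–chain tautomerism of 21 exposes the (3E)-α-bromoenone 22 (acetyl cis to C5), whose iminium ion with the hindered primary ammonium salt accepts hydride at C4 from the Hantzsch ester (organocatalytic conjugate transfer hydrogenation); hydrolysis gives bromoketone 23, which recloses, and C3 (through enamine/enol) and C2 (through ring opening) should equilibrate under the same conditions to the chair with Br, CH3 and the C5 side chain equatorial and the anomeric OH axial, which is the (2R,3S) target.

**Compound list**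

1 | ethyl levulinate | CCOC(=O)CCC(C)=O | starting material
2 | ethyl 3-(2-methyl-1,3-dioxolan-2-yl)propanoate | CCOC(=O)CCC1(C)OCCO1 | intermediate
3 | 3-(2-methyl-1,3-dioxolan-2-yl)propanoic acid | OC(=O)CCC1(C)OCCO1 | intermediate
4 | (R)-4-benzyl-1,3-oxazolidin-2-one | O=C1N[C@H](Cc2ccccc2)CO1 | starting material
5 | 2,2-dimethylpropanoic 3-(2-methyl-1,3-dioxolan-2-yl)propanoic anhydride (not isolated) | CC(C)(C)C(=O)OC(=O)CCC1(C)OCCO1 | intermediate
6 | (4R)-4-benzyl-3-[3-(2-methyl-1,3-dioxolan-2-yl)propanoyl]-1,3-oxazolidin-2-one | CC1(CCC(=O)N2[C@H](Cc3ccccc3)COC2=O)OCCO1 | intermediate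
7 | tert-butyl bromoacetate | CC(C)(C)OC(=O)CBr | starting material
8 | tert-butyl (3S)-4-[(4R)-4-benzyl-2-oxo-1,3-oxazolidin-3-yl]-3-[(2-methyl-1,3-dioxolan-2-yl)methyl]-4-oxobutanoate | CC(C)(C)OC(=O)C[C@H](CC1(C)OCCO1)C(=O)N1[C@H](Cc2ccccc2)COC1=O | intermediate
9 | tert-butyl (3S)-3-(hydroxymethyl)-4-(2-methyl-1,3-dioxolan-2-yl)butanoate (not isolated) | CC(C)(C)OC(=O)C[C@H](CC1(C)OCCO1)CO | intermediate
10 | (4S)-4-[(2-methyl-1,3-dioxolan-2-yl)methyl]oxolan-2-one | O=C1C[C@H](CC2(C)OCCO2)CO1 | intermediate
11 | (3S,4S)-3-methyl-4-[(2-methyl-1,3-dioxolan-2-yl)methyl]oxolan-2-one | C[C@@H]1C(=O)OC[C@H]1CC1(C)OCCO1 | intermediate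
12 | (3S,4R)-3-chloro-3-methyl-4-[(2-methyl-1,3-dioxolan-2-yl)methyl]oxolan-2-one | C[C@@]1(Cl)C(=O)OC[C@H]1CC1(C)OCCO1 | intermediate
13 | (3S,4R)-3-chloro-3-methyl-4-[(2-methyl-1,3-dioxolan-2-yl)methyl]oxolan-2-ol (anomeric mixture) | C[C@@]1(Cl)C(O)OC[C@H]1CC1(C)OCCO1 | intermediate
14 | bromoform | BrC(Br)Br | starting material
15 | (2R,3S,4E)-5-bromo-3-chloro-3-methyl-2-[(2-methyl-1,3-dioxolan-2-yl)methyl]pent-4-en-1-ol | C[C@@](Cl)(/C=C/Br)[C@@H](CO)CC1(C)OCCO1 | intermediate
16 | (4R,5S,6E)-7-bromo-5-chloro-4-(hydroxymethyl)-5-methylhept-6-en-2-one (not isolated) | C[C@@](Cl)(/C=C/Br)[C@@H](CO)CC(C)=O | intermediate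
17 | (4R)-4-[(2S,3E)-4-bromo-2-chlorobut-3-en-2-yl]-2-methyloxolan-2-ol (anomeric mixture, not isolated) | C[C@@](Cl)(/C=C/Br)[C@H]1COC(C)(O)C1 | intermediate
18 | (3R)-3-[(2S,3E)-4-bromo-2-chlorobut-3-en-2-yl]-5-methyl-2,3-dihydrofuran | C[C@@](Cl)(/C=C/Br)[C@H]1COC(C)=C1 | intermediate
19 | (1S,4R,5R)-6,6-dibromo-4-[(2S,3E)-4-bromo-2-chlorobut-3-en-2-yl]-1-methyl-2-oxabicyclo[3.1.0]hexane (expected anti adduct, not isolated) | C[C@@](Cl)(/C=C/Br)[C@H]1CO[C@@]2(C)[C@@H]1C2(Br)Br | intermediate
20 | (3R)-5-bromo-3-[(2S,3E)-4-bromo-2-chlorobut-3-en-2-yl]-6-methyl-2,3-dihydropyrylium bromide (not isolated) | C[C@@](Cl)(/C=C/Br)[C@H]1C[O+]=C(C)C(Br)=C1.[Br-] | intermediate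
21 | (2R,5R)-3-bromo-5-[(2S,3E)-4-bromo-2-chlorobut-3-en-2-yl]-2-methyl-5,6-dihydro-2H-pyran-2-ol (C2 equilibrating, major anomer drawn) | C[C@@](Cl)(/C=C/Br)[C@H]1CO[C@@](C)(O)C(Br)=C1 | intermediate
22 | (3E,5R,6S,7E)-3,8-dibromo-6-chloro-5-(hydroxymethyl)-6-methylocta-3,7-dien-2-one (not isolated) | CC(=O)/C(Br)=C\[C@H](CO)[C@](C)(Cl)/C=C/Br | intermediate
23 | (5R,6S,7E)-3,8-dibromo-6-chloro-5-(hydroxymethyl)-6-methyloct-7-en-2-one (C3 epimers, not isolated) | CC(=O)C(Br)C[C@H](CO)[C@](C)(Cl)/C=C/Br | intermediate
24 | (2R,3S,5R)-3-bromo-5-[(2S,3E)-4-bromo-2-chlorobut-3-en-2-yl]-2-methyloxan-2-ol | C[C@@](Cl)(/C=C/Br)[C@H]1CO[C@@](C)(O)[C@@H](Br)C1 | target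

**Step count**

Total steps: 12. Longest linear sequence: 12 steps (from 1).

**Steps most likely to fail**

1. Step 11. The ring-expanded cation 20 (or its anomeric bromide) may lose a proton from C5 or from the C2 methyl group faster than it is hydrated, giving dienes and eroding C5; the alkoxide may also remove HCl from the tertiary allylic chloride. The fallback is the acyclic form of the same carbene homologation, which has no cyclic cation; it sets out from 15 and comes back at 23. Compound 15 is hydrolysed as in the first stage of step 10 and the mixture of 16 and 17 is isolated without dehydration. Me3SiOTf and Et3N in CH2Cl2 at 0 °C silylate the alcohol and convert the ketone into the more substituted silyl enol ether, trimethyl{[(2Z,4R,5S,6E)-7-bromo-5-chloro-5-methyl-4-[(trimethylsilyloxy)methyl]hepta-2,6-dien-2-yl]oxy}silane F1. Dibromocarbene (CHBr3, KOC(CH3)3, pentane, −30 °C) adds to this enol ether, and the siloxydibromocyclopropane opens on warming and dilute citric acid work-up with loss of the silyl group and bromide. This known 2-haloenone synthesis should give (3Z,5R,6S,7E)-3,8-dibromo-6-chloro-5-(hydroxymethyl)-6-methylocta-3,7-dien-2-one F2, the geometric isomer of 22. F2 is reduced under the conditions of step 12 to 23, which closes and equilibrates to 24.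

2. Step 12. Iminium formation may be slow because 21 is largely ring-closed; the α-bromoketone may lose bromine reductively or alkylate the amine catalyst; and the C3 equilibrium may be only weakly biased. The fallback locks the open chain and uses a boron hydride; it sets out from 21 and comes back at 23. Et3SiCl and imidazole in DMF at 0 °C should drain the ring–chain equilibrium through the primary hydroxyl to give (3E,5R,6S,7E)-3,8-dibromo-6-chloro-6-methyl-5-[(triethylsilyloxy)methyl]octa-3,7-dien-2-one F3, whose s-cis enone geometry suits uncatalysed 1,4-hydroboration. Catecholborane in THF (−20 °C → rt) followed by pH 7 buffer should give (5R,6S,7E)-3,8-dibromo-6-chloro-6-methyl-5-[(triethylsilyloxy)methyl]oct-7-en-2-one F4. HF·pyridine in THF removes the silyl group to give 23, which closes to 24. If the epimer ratio at C3 remains poor, the mixture is equilibrated with the ammonium salt of step 12 and the minor epimer recycled.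

3. Step 9. Release of the aldehyde from the lactol may be slow, so that excess divalent chromium reduces the α-chloro aldehyde or the allylic C–Cl bond of the product by single-electron transfer. The fallback is chromium-free; it sets out from 13 and comes back at 15. A boron–Wittig reaction of 13 with CH2(Bpin)2 and lithium 2,2,6,6-tetramethylpiperidide (2.2 equiv, THF, −78 → 0 °C) should give the E-alkenylboronate (2R,3R,4E)-3-chloro-3-methyl-2-[(2-methyl-1,3-dioxolan-2-yl)methyl]-5-(4,4,5,5-tetramethyl-1,3,2-dioxaborolan-2-yl)pent-4-en-1-ol F5 (the descriptor at C3 changes only because boron lowers the priority of the vinyl branch). Ipso-bromodeboronation with NBS in MeCN at 0 °C in the dark, with retention of alkene geometry, then gives 15.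

**Further compounds**

F1 | step 11 | trimethyl{[(2Z,4R,5S,6E)-7-bromo-5-chloro-5-methyl-4-[(trimethylsilyloxy)methyl]hepta-2,6-dien-2-yl]oxy}silane | C/C(O[Si](C)(C)C)=C/[C@H](CO[Si](C)(C)C)[C@](C)(Cl)/C=C/Br
F2 | step 11 | (3Z,5R,6S,7E)-3,8-dibromo-6-chloro-5-(hydroxymethyl)-6-methylocta-3,7-dien-2-one | CC(=O)/C(Br)=C/[C@H](CO)[C@](C)(Cl)/C=C/Br
F3 | step 12 | (3E,5R,6S,7E)-3,8-dibromo-6-chloro-6-methyl-5-[(triethylsilyloxy)methyl]octa-3,7-dien-2-one | CC(=O)/C(Br)=C\[C@H](CO[Si](CC)(CC)CC)[C@](C)(Cl)/C=C/Br
F4 | step 12 | (5R,6S,7E)-3,8-dibromo-6-chloro-6-methyl-5-[(triethylsilyloxy)methyl]oct-7-en-2-one (C3 epimers) | CC(=O)C(Br)C[C@H](CO[Si](CC)(CC)CC)[C@](C)(Cl)/C=C/Br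
F5 | step 9 | (2R,3R,4E)-3-chloro-3-methyl-2-[(2-methyl-1,3-dioxolan-2-yl)methyl]-5-(4,4,5,5-tetramethyl-1,3,2-dioxaborolan-2-yl)pent-4-en-1-ol | C[C@@](Cl)(/C=C/B1OC(C)(C)C(C)(C)O1)[C@@H](CO)CC1(C)OCCO1
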